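The data were generated by integration for substances that don't exist, noise included.

| flask | substrate | gas phase | remark | time |
|---|---|---|---|---|
| red | 10 mM | 1 mM (held) | run made earlier |  |
| ochre | 15 mM | 1 mM (held) | run made earlier |  |
| flask | 20 mM | 1.0 mM (held) |  | 15 h |

| run | time / h | target / % | substrate / % |
|---|---|---|---|
| red | 4.00 | 11.1 | 88.8 |
| red | 5.00 | 14.6 | 85.4 |
| red | 6.00 | 18.0 | 82.5 |
| red | 8.00 | 23.5 | 76.1 |
| red | 10.0 | 29.6 | 70.6 |
| ochre | 4.00 | 9.7 | 90.3 |
| ochre | 5.00 | 12.7 | 87.7 |
| ochre | 6.00 | 15.5 | 85.2 |
| ochre | 8.00 | 20.3 | 79.5 |
| ochre | 10.0 | 25.0 | 74.5 |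

(readings scatter by 0.3 percentage points)

**Two questions.** We have two questions about the flask: when target stands highest, and how high.

* time up to 15 h at which target stands highest
* the amount of target, in percent of the substrate charged, at that time

- at the start none of the gas is dissolved
- what was read earlier has a scatter of 0.3 percentage points, one standard deviation
- steps thought possible: gas phase <-> dissolved gas; substrate + dissolved gas -> target; dissolved gas -> decomposed reagent

**Rate curve.** From 4.00 h to 10.0 h, target grows at 0.308 mM h⁻¹ in red and 0.383 mM h⁻¹ in ochre. The rate rises by a factor 1.24, less than the factor 1.50 between the charges. So we use a Michaelis curve, r = aS/(S+K), with r the rate and S the substrate. Taking each run at its mean substrate gives the half-rate level K, 9.44 mM, and the ceiling rate a, 0.674 mM h⁻¹. Both are loose readings. Run back, the two lines show a mean lag of 0.298 h.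

**Our reckoning.** On this curve the flask runs at 0.458 mM h⁻¹ at its full charge and near 0.394 mM h⁻¹ towards its end, with target still rising, and we take 15 h as the best time. Averaging those two rates gives a factor 0.930, and the lag gives a factor 0.980. Together they put target in the flask at 31.3% at the end, in our reckoning.

**The forecast.** It gives 15 h and 31%, noting that “no listed step consumes it”. It reads a lag of about 0.7 h, against our 0.298 h.

**The result.** The flask gives 15.0 h and 33.0%, 1.7 percentage points above our reckoning. The loss of dissolved gas to decomposed reagent leaves the best time unchanged.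

    gas phase ⇌ dissolved gas, rate k1*(csat - [dissolved gas]) (kL = 0.845 h⁻¹)
    substrate + dissolved gas → target (k = 63.4 M⁻¹ h⁻¹)
    dissolved gas → decomposed reagent (k = 0.0417 h⁻¹)

**Neighbouring flask.** Now charge the neighbouring flask with 12 mM of substrate. The same a and K give a rate of 0.377 mM h⁻¹ at its full charge and 0.274 mM h⁻¹ towards its end. Its averaging factor is 0.863, lower than the 0.930 of the flask with 20 mM. With the same lag, our reckoning puts target at 39.9% of its charge. The simulated neighbouring flask holds target at 40.3% of its charge at its end.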